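The runs are simulated from invented constants.

**Early readings.** In the first minutes of the birch run, which is this very flask followed so far, the single-handed free catalyst gives more left-handed product than right-handed product: 3.7% against 2.4% at 8.00 min.

| setting | birch | flask |
|---|---|---|
| left-handed substrate | 0.11 M | 0.11 M |
| right-handed substrate | 0.11 M | 0.11 M |
| reagent | 0.60 equiv | 0.600 equiv |
| free catalyst | 10 mol% | 10 mol% |
| impurity | 3.6 mM | 3.6 mM |
| remark | the very flask that is asked about, followed so far |  |
| time |  | 5.0 h |

birch run (percent of the left-handed substrate and right-handed substrate together charged)

| time / min | left-handed product / % | right-handed product / % |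
|---|---|---|
| 4.00 | 3.7 | 1.4 |
| 8.00 | 3.7 | 2.4 |
| 15.0 | 5.8 | 3.7 |
| 30.0 | 11.1 | 8.3 |
| 50.0 | 14.3 | 9.1 |

(readings scatter by 1 percentage point)

- free catalyst is single-handed; left-handed substrate and right-handed substrate are mirror images of each other, charged as a racemate, each of them at the stated concentration
- an excess is the difference of the two amounts in percent of their sum
- an excess is below zero if the other one leads

- excess of left-handed product over right-handed product in the product at 6.0 min
- excess of left-handed product over right-handed product in the product at 5.0 h
- part of the left-handed substrate and right-handed substrate charged together that has reacted at 5.0 h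

**Two excesses.** Pooling the readings at 4.00 min and 8.00 min gives an excess of 32.1%, which I take for the early time. It is a loose reading: each value carries a scatter of 1 percentage point. The readings at 50.0 min give 22.2%, and I keep that for the end.

**Conversion ceiling.** Each product molecule costs one reagent molecule, and the equivalents are counted on the left-handed substrate. So the flask holds 0.0660 M of reagent against 0.220 M of substrate together, which makes reagent the limiting reagent. It covers 30.0% of the substrate. At the pace between 8.00 min and 50.0 min that charge lasts 1.21 h. The pace should slow as reagent thins, but 5.0 h is longer than that span, by a factor of 4.13, so I count the reagent as turned over by then.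

A catalyst also holds substrate while it works, and that substrate is neither free nor product. I assume each impurity molecule removes one catalyst molecule, which leaves 7.40 mM working. The conversion ceiling, meaning reagent plus working catalyst over substrate charged, is then 33.4%, and that is my answer for the conversion.

**The forecast.** The forecast gives 28%, 16% and 48% (range 33% to 60%), taking “its 0.60 equiv refers to total substrate”, whereas I count the equivalents on the left-handed substrate and arrive at 33.4%.

**The result.** The flask gives 32.4%, 23.3% and 33.1%, the last standing 0.30 points under the ceiling.

    free catalyst + left-handed substrate ⇌ catalyst intermediate A (K = 230 M⁻¹, k = 2500 M⁻¹ h⁻¹)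
    free catalyst + right-handed substrate ⇌ catalyst intermediate B (K = 280 M⁻¹, k = 1900 M⁻¹ h⁻¹)
    reagent + catalyst intermediate A → free catalyst + left-handed product (k = 400 M⁻¹ h⁻¹)
    reagent + catalyst intermediate B → free catalyst + right-handed product (k = 170 M⁻¹ h⁻¹)
    left-handed substrate ⇌ right-handed substrate (k = 0.330 h⁻¹)
    free catalyst ⇌ dormant form (K = 4.80, k = 0.370 h⁻¹)
    free catalyst + impurity → spent catalyst (k = 21000 M⁻¹ h⁻¹)

**More reagent.** At 5.00 h this flask holds 18.5% left-handed product and 11.5% right-handed product, with 0.0079% of its reagent left, while catalyst intermediate A and catalyst intermediate B stand at 28.0% and 34.6% of the catalyst charged. The neighbour flask with 1.50 equiv of reagent, other charges held, has a ceiling by the same reckoning of 78.4%. With 0.026% of its reagent left at 5.00 h, that neighbour flask has reacted 77.7%.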